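The question was which of the three flasks held the most target at the end, and how much, when the same substrate also pairs into homo dimer.

| setting | north | south | north-west |
|---|---|---|---|
| substrate | 42 mM | 42 mM | 42 mM |
| free catalyst | 42 µM | 42 µM | 42 µM |
| temperature | 55 °C |  | 40 °C |
| time | 2.0 min | 2.0 min | 2.0 min |
| remark |  | at 55 °C until 25 s, from then on at 40 °C |  |

1. the flask that comes out highest in amount of target, in percent of the substrate charged, or "all alike" when all lie within 1.5 percentage points (north / south / north-west / all alike)
2. target at the end, in percent of the substrate charged, north
3. target at the end, in percent of the substrate charged, south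
4. target at the end, in percent of the substrate charged, north-west

    substrate + free catalyst → catalyst intermediate A (k1 = 274 L mol⁻¹ s⁻¹, Ea1 = 36.0 kJ mol⁻¹)
    catalyst intermediate A ⇌ catalyst intermediate B (K2 = 3.96, k2 = 7.11 s⁻¹, Ea2 = 63.0 kJ mol⁻¹, ΔH2 = −2.00 kJ mol⁻¹)
    catalyst intermediate B → free catalyst + target (k3 = 10.2 s⁻¹, Ea3 = 69.0 kJ mol⁻¹)
    2 substrate → homo dimer (k4 = 0.0652 L mol⁻¹ s⁻¹, Ea4 = 67.0 kJ mol⁻¹)
    free catalyst ⇌ dormant form (K5 = 0.39, k5 = 0.00125 s⁻¹, Ea5 = 82.0 kJ mol⁻¹, ΔH5 = 8.00 kJ mol⁻¹)
    (constants at 40 °C)

- percentages count the substrate that a species holds: one homo dimer counts as two
- two of one species on the left: rate k times its square, two consumed each time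
- all constants are for 40 °C and move with temperature by the activation energies and enthalpies

With all catalyst free, substrate entered the catalyst 1.22 times as fast as it entered the dimer in north, and 2.10 times as fast in north-west. North-west stood higher because dimerisation's activation energy lies 31.0 kJ mol⁻¹ above that of binding. I called this the split ratio: the binding constant times free catalyst, over twice the dimerisation constant times substrate, a selectivity factor. Dividing the two rates removed time, and integrating over substrate gave a ceiling on target: the split times the natural logarithm of one plus its inverse. That came to 73.0% in north and 81.8% in north-west.

Beside that high ceiling, the clock in north-west looked contradictory. Each catalyst had to turn 1000 times to bring the whole charge to target, but one round in north-west at the starting substrate took 0.350 s, allowing 343 rounds. The clock's bound on target in north-west came to 34.3%. The ceiling speaks of a flask with its substrate gone, and the clock speaks of the asked time. Once the round was running at the starting substrate in north-west, I reckoned free catalyst at 24.8% of the catalyst charged, so the working split was 0.521: in that reckoning substrate entered the dimer faster than the catalyst. In north-west the steps after binding took longer than binding, and their activation energies, 63.0 kJ mol⁻¹ and 69.0 kJ mol⁻¹, exceed the 36.0 kJ mol⁻¹ of binding, so heat shortens the round while lowering the split. My reckoning stopped there, with no estimate of the end target in north or south.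

The forecast named north, because “the faster turnover outweighs them”. It gave 47% for north (43% to 51%), 35.5% for south (32% to 39%) and 28.7% for north-west (26% to 31.5%).

The simulation put north highest, with 48.2% there, 35.5% in south and 29.2% in north-west, within the forecast's ranges. North led at the asked time but not at 20.0 min, when north-west held 64.0% of target against 58.3% in north, the order of the two ceilings. In north, the split counted with the catalyst and substrate then standing rose from 1.4 at 0.644 min to 7.7 at 2.00 min. A neighbour of north charged with 0.17 mM of free catalyst started at a split of 4.94, a ceiling of 91.1%, and ended with 82.9% of target and 0.039% of substrate left.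

(The constants used here are invented; what happens was integrated by code.)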